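I began from a one-step world: gas crosses into the solution, the reaction takes it out again, and I took the two flows as equal at each moment (a quasi-steady state).

| flask | substrate | gas phase | free catalyst | remark | time |
|---|---|---|---|---|---|
| red | 0.42 M | 15 mM (held) | 0.034 mol% | run made earlier |  |
| grey | 0.42 M | 15 mM (held) | 0.075 mol% | run made earlier |  |
| green | 0.63 M | 15 mM (held) | 0.05 mol% | run made earlier |  |
| flask | 0.42 M | 15 mM (held) | 0.05 mol% |  | 80 min |

| run | time / min | target / % | substrate / % |
|---|---|---|---|
| red | 8.00 | 11.8 | 88.6 |
| red | 12.0 | 17.8 | 82.3 |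
| red | 20.0 | 29.0 | 70.2 |
| red | 40.0 | 51.1 | 47.9 |
| red | 60.0 | 66.5 | 29.5 |
| red | 90.0 | 79.6 | 14.6 |
| grey | 8.00 | 13.8 | 85.4 |
| grey | 12.0 | 20.8 | 78.4 |
| grey | 20.0 | 34.7 | 64.6 |
| grey | 40.0 | 60.8 | 34.0 |
| grey | 60.0 | 75.9 | 13.7 |
| grey | 90.0 | 83.2 | 1.8 |
| green | 20.0 | 24.2 | 74.7 |
| green | 40.0 | 46.8 | 50.1 |
| green | 60.0 | 63.6 | 30.3 |
| green | 80.0 | 74.7 | 14.4 |
| green | 90.0 | 78.5 | 9.4 |

(readings scatter by 0.5 percentage points)

- at the start none of the gas phase is in solution

- the target standing at 80 min, as a percentage of the substrate charged
- concentration of dissolved gas in solution at 80 min, in percent of saturation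

The inflow falls from its full value into gas-free solution to zero at saturation, so the dissolved gas, as a share of saturation, is one minus the consumption rate divided by that full value. Between 8.00 min and 20.0 min the red run made target at 6.02 mM min⁻¹ and the grey run at 7.32 mM min⁻¹, although grey carried about twice the catalyst. I let two resistances add, with the catalyst's falling as its loading rises. That gave the transfer ceiling, the highest rate at which gas can enter the solution, as 8.90 mM min⁻¹.

Between 60.0 min and 90.0 min red lost substrate at 2.09 mM min⁻¹ and grey at 1.67 mM min⁻¹. The flask's loading lies between theirs , so I took their mean, 1.88 mM min⁻¹, and reckoned 78.9% of saturation at 80 min.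

The forecast gave 81.8% of target and 75% of saturation, on the ground, in its words: “This points to gas-transfer limitation”. My figure for the gas differed from the forecast's.

The flask gave 80.9% of target and 82.0% of saturation, which is higher than my reckoning and higher than the forecast.

    substrate + dissolved gas + free catalyst → free catalyst + target (k = 27000 L² mol⁻² min⁻¹)
    gas phase ⇌ dissolved gas, rate k2*(csat - [dissolved gas]) (kL = 0.630 min⁻¹)
    target + free catalyst ⇌ isomer of the product + free catalyst, rate k3*[free catalyst]*[target] forward; the back reaction follows from the equilibrium constant (K = 1.20, k = 16.0 L mol⁻¹ min⁻¹)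
    free catalyst → spent catalyst (k = 0.00810 min⁻¹)

I then read the same flask earlier, at 30.0 min, where substrate stood at 53.0%. At 40.0 min, half of the asked time, substrate in this flask stood at 40.4%. Between those two readings the loss averages 5.31 mM min⁻¹, and my ceiling, as I had read it from the runs, turns that average into 40.3% of saturation. At 30.0 min the flask held 0.00576 M of dissolved gas, which is 38.4% of saturation. At 40.0 min, half of the asked time, the flask held 0.00703 M of dissolved gas, which is 46.8% of saturation.

The earlier runs and the new flask are simulated from invented constants, noise included.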